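**Retrosynthetic overview**

1. Numbering: C1 = CH(OAc) next to the alkene, C2=C3, C4 = CH(OBz), C5 = C(OH)(C7H2OBz), C6 = CH(OAc). The ring is drawn with C1 to C6 clockwise and beta means towards the viewer, so C7 and O6 are beta and O1, O4, O5 are alpha.
2. The target comes from diacetylation of the 1,5,6-triol. The triol comes from an allylsilane by epoxidation anti to silicon and Peterson-type opening, which turns C1=C2/C3–SiMe3 into C1–O/C2=C3. The allylsilane comes from a C7 aldehyde by reduction and a benzoyl shift from O5 to O7.
3. The aldehyde comes from one enantioselective Diels–Alder reaction. It closes the only carbocycle by making C3–C4 and C6–C5 from two achiral chains: a 1-silyloxy-4-silyl diene (C6–C1–C2–C3) and the dibenzoate of triose reductone (C4=C5–C7HO).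
4. Enabling feature: in the six-membered ring O4 and O5 are cis (a masked (Z)-enediol diester) and the branch C7 on C5 is cis to O6 on the neighbouring carbon (endo rule). The array C6(O)–C1(O)–C2=C3 is what an allylsilane C1=C2–C3–Si leaves after oxidation.
5. The diene comes from allyltrimethylsilane and crotonaldehyde. The dienophile comes from malonaldehyde and two benzoyloxy units. One ring is formed, in step 6.

Key step: step 6

Assumption: the sense of induction is taken from the accepted model for 2-substituted enals on oxazaborolidinium ions (formyl C–H···O contact, one face of the s-trans enal covered by a phenyl group). For this dienophile the model predicts that the (R)-catalyst leaves the Si face at C5 and C4 open. Should the sense be opposite, the equally available (S)-catalyst is used.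

**Step 1**
Reactants: 1 allyltrimethylsilane; 2 (E)-crotonaldehyde
Product: 3 (E)-4-(trimethylsilyl)but-2-enal
Conditions: 2 (3 equiv), second-generation Grubbs catalyst RuCl2(=CHPh)(PCy3)(SIMes) (SIMes = 1,3-dimesitylimidazolidin-2-ylidene, 2 mol %), CH2Cl2, 40 °C
Reagents that add atoms: none
Why: Olefin cross-metathesis between an electron-rich terminal allylsilane and an electron-poor enal is a selective pairing that should give the (E)-enal, with loss of volatile propene driving the exchange.

**Step 2**
Reactants: 3 (E)-4-(trimethylsilyl)but-2-enal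
Product: 5 (1E,3E)-1-(tert-butyldimethylsilyloxy)-4-(trimethylsilyl)buta-1,3-diene, via potassium dienolate 4 (not isolated)
Conditions: KOt-Bu, THF, −78 °C; then TBSCl, −78 °C to 0 °C
Reagents that add atoms: tert-butyldimethylsilyl chloride CC(C)(C)[Si](C)(C)Cl; potassium tert-butoxide CC(C)(C)[O-].[K+] (potassium of intermediate 4 only)
Why: Kinetic gamma-deprotonation of the s-trans enal (protons vinylogously activated and alpha to silicon) followed by O-silylation of the dienolate is the standard route to (1E)-dienol derivatives, and the bulky SiMe3 group takes the E position at the new terminal double bond.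

**Step 3**
Reactants: 6 1,1,3,3-tetramethoxypropane
Product: 8 sodium (E)-3-oxoprop-1-en-1-olate (sodium malonaldehyde), via malonaldehyde 7 (not isolated)
Conditions: cat. HCl, H2O, rt; then NaOH (1 equiv), 0 °C; evaporation, trituration with acetone
Reagents that add atoms: water O; sodium hydroxide [Na+].[OH-]
Why: Acid-catalysed acetal hydrolysis followed by neutralisation of the strongly acidic enol should give the storable sodium enolate in its extended (E) form.

**Step 4**
Reactants: 8 sodium malonaldehyde
Product: 9 2-(benzoyloxy)propanedial (2-benzoyloxymalonaldehyde, largely enolised)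
Conditions: (PhCO2)2 (1.0 equiv), DMF, 0 °C to rt; 1 M HCl work-up
Reagents that add atoms: dibenzoyl peroxide O=C(OOC(=O)c1ccccc1)c1ccccc1
Why: Alpha-benzoyloxylation of a 1,3-dicarbonyl enolate with dibenzoyl peroxide, in which the soft central carbon attacks the O–O bond as it does for malonates, beta-keto esters and enamines.

**Step 5**
Reactants: 9 2-(benzoyloxy)propanedial
Product: 10 (Z)-2,3-bis(benzoyloxy)prop-2-enal (triose reductone dibenzoate; the two benzoates cis, O3 trans to CHO)
Conditions: BzCl, Et3N, CH2Cl2, −20 °C; recrystallisation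
Reagents that add atoms: benzoyl chloride O=C(Cl)c1ccccc1
Why: O-acylation of the extended malonaldehyde-type enolate places the new benzoate trans to the formyl group, as in the known 3-acyloxy- and 3-alkoxy-2-substituted acroleins, which is the (Z) geometry needed for the cis O4/O5 pair.

**Step 6**
Reactants: 5 (1E,3E)-1-(tert-butyldimethylsilyloxy)-4-(trimethylsilyl)buta-1,3-diene; 10 (Z)-2,3-bis(benzoyloxy)prop-2-enal
Product: 11 (3R,4R,5S,6S)-4,5-bis(benzoyloxy)-6-(tert-butyldimethylsilyloxy)-3-(trimethylsilyl)cyclohex-1-ene-5-carbaldehyde (route numbering: SiMe3, C7HO and OTBS beta; both benzoates alpha)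
Conditions: (R)-3,3-diphenyl-1-(2-methylphenyl)tetrahydro-1H,3H-pyrrolo[1,2-c][1,3,2]oxazaborole (C24H24BNO, 20 mol %) + HN(SO2CF3)2 (18 mol %), CH2Cl2, −78 °C to −40 °C
Reagents that add atoms: none
Why: The boron Lewis acid binds the formyl oxygen of 10 and 5 adds in a concerted, asynchronous normal-demand Diels–Alder reaction in which the C3–C4 bond runs ahead of the C6–C5 bond; the closest known reactions are the cycloadditions of 1-acyloxy-4-silylbutadienes with acrylic dienophiles, those of 2-acyloxyacroleins with dienes, and the oxazaborolidinium-catalysed additions of silyloxydienes to 2-substituted enals. The only ring, the cyclohexene C1–C6, is closed by an intermolecular suprafacial [4+2] union of the diene termini C3 and C6 with C4 and C5. Regiochemistry is matched on both partners: C3 is the nucleophilic terminus because the charge that develops over C2–C1–C6 is stabilised by O6 and by hyperconjugation with the C3–Si bond, and C4 is the electrophilic beta carbon of the enal. Relative configuration follows from geometry and the endo rule: the (1E,3E)-diene puts SiMe3 and O6 cis, the (Z)-enal puts O4 and O5 cis, and the endo position of the coordinated formyl group, which is also the less crowded one since it sets the small C4–H and not a benzoate beside SiMe3, puts C7 cis to O6. Absolute configuration at C3, C4, C5 and C6 is set by the catalyst, whose phenyl group covers the Re face of the s-trans enal held by the formyl C–H···O contact, so that the diene reaches the Si face at C5 and C4. The step needs carbon–carbon rather than carbonyl addition and no silyl transfer, which the weakly polarised mono-oxygenated diene, the bulky tert-butyldimethylsilyl group, the slight deficit of HN(SO2CF3)2 relative to the oxazaborolidine and the low temperature should secure.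

**Step 7**
Reactants: 11 Diels–Alder aldehyde
Product: 13 allylsilane alcohol (3R,4R,5S,6S; C5–OH alpha free; benzoates on O4 and O7; OTBS on O6; SiMe3 on C3), via primary alcohol 12 (not isolated)
Conditions: NaBH4, THF/EtOH, −20 °C to rt; aq. NH4Cl work-up
Reagents that add atoms: none
Why: Borohydride reduction of the non-enolisable aldehyde is chemoselective over the esters, and the C7 alkoxide then takes over the benzoyl group of O5 through a five-membered orthoester anion (1,2-acyl migration, tertiary to primary); since benzoates are the only acyl groups present, any detour via O4 ends at the same compound, and no stereocentre is touched.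

**Step 8**
Reactants: 13 allylsilane alcohol
Product: 16 triol (1R,4S,5R,6S; O1–H alpha; O5–H alpha; O6–H beta; benzoates on O4 and O7; alkene C2=C3), via alpha-epoxide 14 (not isolated), via silyl ether 15 (not isolated)
Conditions: mCPBA, CH2Cl2, 0 °C; aqueous wash; then HF·pyridine, THF, 0 °C to rt
Reagents that add atoms: 3-chloroperoxybenzoic acid O=C(OO)c1cccc(Cl)c1
Why: Peracid epoxidation of the allylsilane should occur on the alpha face, anti to SiMe3 and OTBS and guided by the homoallylic C5–OH, which sets C1; HF then triggers the anti Peterson-type (beta-silyl) opening of the C2–O bond to give the C2=C3 alkene with O1 retained, and cleaves the silyl ether at O6.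

**Step 9**
Reactants: 16 triol
Product: 17 target
Conditions: Ac2O, pyridine, cat. 4-(dimethylamino)pyridine, CH2Cl2, 0 °C to rt
Reagents that add atoms: acetic anhydride CC(=O)OC(C)=O
Why: Standard O-acylation in which the two secondary hydroxyl groups at C1 and C6 are acetylated while the hindered tertiary C5–OH stays free, with no stereocentre affected.

**Compound list**

1 | allyltrimethylsilane | C=CC[Si](C)(C)C | starting material
2 | (E)-crotonaldehyde | C/C=C/C=O | starting material
3 | (E)-4-(trimethylsilyl)but-2-enal | O=C/C=C/C[Si](C)(C)C | intermediate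
4 | potassium (1E,3E)-4-(trimethylsilyl)buta-1,3-dien-1-olate | [K+].[O-]/C=C/C=C/[Si](C)(C)C | intermediate
5 | (1E,3E)-1-(tert-butyldimethylsilyloxy)-4-(trimethylsilyl)buta-1,3-diene | CC(C)(C)[Si](C)(C)O/C=C/C=C/[Si](C)(C)C | intermediate
6 | 1,1,3,3-tetramethoxypropane | COC(OC)CC(OC)OC | starting material
7 | malonaldehyde (propanedial) | O=CCC=O | intermediate
8 | sodium (E)-3-oxoprop-1-en-1-olate | [Na+].[O-]/C=C/C=O | intermediate
9 | 2-(benzoyloxy)propanedial | O=CC(C=O)OC(=O)c1ccccc1 | intermediate
10 | (Z)-2,3-bis(benzoyloxy)prop-2-enal | O=C/C(OC(=O)c1ccccc1)=C/OC(=O)c1ccccc1 | intermediate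
11 | (3R,4R,5S,6S)-4,5-bis(benzoyloxy)-6-(tert-butyldimethylsilyloxy)-3-(trimethylsilyl)cyclohex-1-ene-5-carbaldehyde (route numbering) | CC(C)(C)[Si](C)(C)O[C@H]1C=C[C@@H]([Si](C)(C)C)[C@H](OC(=O)c2ccccc2)[C@@]1(OC(=O)c2ccccc2)C=O | intermediate
12 | (3R,4R,5S,6S)-6-(tert-butyldimethylsilyloxy)-5-(hydroxymethyl)-3-(trimethylsilyl)cyclohex-1-ene-4,5-diyl dibenzoate (route numbering) | CC(C)(C)[Si](C)(C)O[C@H]1C=C[C@@H]([Si](C)(C)C)[C@H](OC(=O)c2ccccc2)[C@@]1(OC(=O)c2ccccc2)CO | intermediate
13 | [(3R,4R,5S,6S)-4-(benzoyloxy)-6-(tert-butyldimethylsilyloxy)-5-hydroxy-3-(trimethylsilyl)cyclohex-1-en-5-yl]methyl benzoate (route numbering) | CC(C)(C)[Si](C)(C)O[C@H]1C=C[C@@H]([Si](C)(C)C)[C@H](OC(=O)c2ccccc2)[C@@]1(O)COC(=O)c2ccccc2 | intermediate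
14 | (1R,2S,3R,4R,5S,6S)-1,2-alpha-epoxide of 13 | CC(C)(C)[Si](C)(C)O[C@H]1[C@@H]2O[C@@H]2[C@@H]([Si](C)(C)C)[C@H](OC(=O)c3ccccc3)[C@@]1(O)COC(=O)c3ccccc3 | intermediate
15 | [(1R,4S,5S,6S)-4-(benzoyloxy)-6-(tert-butyldimethylsilyloxy)-1,5-dihydroxycyclohex-2-en-5-yl]methyl benzoate (route numbering) | CC(C)(C)[Si](C)(C)O[C@H]1[C@H](O)C=C[C@H](OC(=O)c2ccccc2)[C@@]1(O)COC(=O)c2ccccc2 | intermediate
16 | [(1R,4S,5R,6S)-4-(benzoyloxy)-1,5,6-trihydroxycyclohex-2-en-5-yl]methyl benzoate (route numbering) | O[C@H]1[C@H](O)C=C[C@H](OC(=O)c2ccccc2)[C@@]1(O)COC(=O)c2ccccc2 | intermediate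
17 | [(1R,4S,5S,6S)-1,6-diacetoxy-4-(benzoyloxy)-5-hydroxycyclohex-2-en-5-yl]methyl benzoate (route numbering) | CC(=O)O[C@@H]1C=C[C@H](OC(=O)c2ccccc2)[C@@](O)(COC(=O)c2ccccc2)[C@H]1OC(C)=O | target

**Step count**

Total step count: 9. Longest linear sequence: 7 (steps 3 to 9, from 6).

**Steps most likely to fail**

**1. Step 6.**
- What may go wrong: the cycloaddition of a trisubstituted, donor-bearing enal may be slow at low temperature. Addition to the formyl group may compete. Silyl transfer may release an achiral silyl Lewis acid and erode the facial selectivity.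
- Fallback (catalyst control replaced by racemic synthesis and classical resolution): setting out from 5 and 10, the uncatalysed thermal Diels–Alder reaction (toluene, 100 °C) should give the racemic endo adduct F1. Condensation with (1R,2R)-N,N'-dimethyl-1,2-diphenylethane-1,2-diamine (Et2O, 4 Å molecular sieves, rt) gives the imidazolidine of the wanted enantiomer F2 and the imidazolidine of the unwanted enantiomer F3. These are diastereomers without a new stereocentre at C7 and are separated by chromatography or crystallisation. Mild hydrolysis of F2 (dilute aqueous HCl/Et2O, 0 °C) comes back to the route at 11.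

**2. Step 4.**
- What may go wrong: acyl transfer to the enolate oxygen instead of attack of carbon on the O–O bond, a second oxidation, or hydrolytic loss of the vinylic benzoate during work-up.
- Fallback (oxygen brought in by epoxidation instead of by the peroxide): setting out from 8, O-benzoylation (BzCl, MeCN, 0 °C) gives (E)-3-oxoprop-1-en-1-yl benzoate F4. Epoxidation with dimethyldioxirane (acetone, 0 °C) gives the racemic trans enol ester epoxide F5. On warming or on silica gel it should undergo the classical enol ester epoxide rearrangement (1,2-benzoyloxy shift with formation of the second formyl group), which comes back to the route at 9.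

**3. Step 2.**
- What may go wrong: attack of the alkoxide at silicon with loss of SiMe3 from the vinylogous alpha-silyl aldehyde, self-condensation of the enal, or erosion of the 1E geometry.
- Fallback (silicon introduced after the diene is made): setting out from 2, soft enolisation (TBSOTf, Et3N, Et2O, 0 °C) gives (E)-1-(tert-butyldimethylsilyloxy)buta-1,3-diene F6. Silylative coupling of its terminal CH2 with vinyltrimethylsilane catalysed by RuHCl(CO)(PCy3)2 (toluene, 100 °C), a reaction known for terminal (E)-1,3-dienes and selective for (E)-vinylsilanes, comes back to the route at 5.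

**Further compounds**

F1 | step 6 | racemic 11 (both enantiomers) | CC(C)(C)[Si](C)(C)O[C@H]1C=C[C@@H]([Si](C)(C)C)[C@H](OC(=O)c2ccccc2)[C@@]1(OC(=O)c2ccccc2)C=O.CC(C)(C)[Si](C)(C)O[C@@H]1C=C[C@H]([Si](C)(C)C)[C@@H](OC(=O)c2ccccc2)[C@]1(OC(=O)c2ccccc2)C=O
F2 | step 6 | (4R,5R)-1,3-dimethyl-4,5-diphenylimidazolidin-2-yl derivative of 11 (C7 as aminal carbon) | CC(C)(C)[Si](C)(C)O[C@H]1C=C[C@@H]([Si](C)(C)C)[C@H](OC(=O)c2ccccc2)[C@@]1(OC(=O)c2ccccc2)C2N(C)[C@H](c3ccccc3)[C@@H](c3ccccc3)N2C
F3 | step 6 | (4R,5R)-1,3-dimethyl-4,5-diphenylimidazolidin-2-yl derivative of the enantiomer of 11 | CC(C)(C)[Si](C)(C)O[C@@H]1C=C[C@H]([Si](C)(C)C)[C@@H](OC(=O)c2ccccc2)[C@]1(OC(=O)c2ccccc2)C2N(C)[C@H](c3ccccc3)[C@@H](c3ccccc3)N2C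
F4 | step 4 | (E)-3-oxoprop-1-en-1-yl benzoate | O=C/C=C/OC(=O)c1ccccc1
F5 | step 4 | racemic trans-3-formyloxiran-2-yl benzoate (both enantiomers) | O=C[C@H]1O[C@@H]1OC(=O)c1ccccc1.O=C[C@@H]1O[C@H]1OC(=O)c1ccccc1
F6 | step 2 | (E)-1-(tert-butyldimethylsilyloxy)buta-1,3-diene | CC(C)(C)[Si](C)(C)O/C=C/C=C
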